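## Retrosynthetic overview

1. The strategy rests on ring D: a six-membered carbocycle in which two C(CH3)2 carbons sit between three oxygen-bearing carbons (one enol C–OH, two C=O), the sixth carbon carrying the methine. It is a 1,3,5-trihydroxybenzene ring that has taken up four C-methyl groups, so it is cut at its four C–CH3 bonds back to trihydroxyphenyl compound 16 and iodomethane 17.
2. The C2–C3 bond of ring C is taken back to a flavone, so the key step meets no enolisable CH2. C2 (R) is set afterwards by asymmetric hydrogenation, and the ether cleavage needed after the key step is done on the flavone, before C2 exists.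
3. The bond from the methine to the phloroglucinol ring is cut next: catalytic asymmetric addition of phloroglucinol 14 to the ortho-quinone methide released from C8 sulfone 13, which comes from 7-hydroxy-5-methoxy-6-methylflavone 11, isovaleraldehyde 12 and toluenesulfinate.
4. Order of rings: ring A is bought (2,6-dimethoxytoluene 1), ring B comes with benzoyl chloride 5, ring C is closed by cyclodehydration of a Baker–Venkataraman-type diketone, and ring D is bought as arene 14 and takes its final form last, by dearomatisation, with no ring closure.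

Key step: step 9

Remark 1: CIP descriptors are assigned for the enol tautomer of ring D drawn in the target SMILES; in that form the methine is S and C2 is R.
Remark 2: the hand of each chiral catalyst (steps 8 and 12) is assigned from a first run; the pseudoenantiomeric squaramide and the mirror-image carbene salt are equally available.

## Route

Step 1
Reactants: 1 2,6-dimethoxytoluene
Product: 3 3,5-dimethoxy-4-methylphenol, via pinacol boronate 2 (not isolated)
Conditions: [Ir(OMe)(cod)]2 (1.5 mol%), 4,4'-di-tert-butyl-2,2'-bipyridine (3 mol%), B2pin2 (1.0 equiv), THF, 80 °C; then KHSO5 (Oxone, 2KHSO5·KHSO4·K2SO4), acetone/H2O, 0 °C → rt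
Reagents that add atoms: bis(pinacolato)diboron, CC1(C)OB(OC1(C)C)B1OC(C)(C)C(C)(C)O1 (boron of intermediate 2 only); potassium peroxymonosulfate, [K+].[O-]S(=O)(=O)OO (the phenol oxygen)
Why: Iridium-catalysed C–H borylation is governed by sterics, so this 1,2,3-trisubstituted arene should be borylated only at C4, the one position without an ortho substituent, and boronate-to-phenol oxidation then gives the symmetric phenol.

Step 2
Reactants: 3 3,5-dimethoxy-4-methylphenol
Product: 4 1-(6-hydroxy-2,4-dimethoxy-3-methylphenyl)ethan-1-one
Conditions: Ac2O (1.5 equiv), BF3·OEt2 (3 equiv), 70 °C; then aq. NaOAc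
Reagents that add atoms: acetic anhydride, CC(=O)OC(C)=O
Why: BF3-mediated Friedel–Crafts acetylation (with Fries-type transfer of any O-acetate) goes ortho to the hydroxyl, and since the two ortho positions are equivalent by symmetry a single ketone should form, which fixes the future ring oxygen para to the methyl group.

Step 3
Reactants: 4 1-(6-hydroxy-2,4-dimethoxy-3-methylphenyl)ethan-1-one, 5 benzoyl chloride
Product: 7 5,7-dimethoxy-6-methylflavone, via 1,3-diketone 6 (not isolated)
Conditions: LiN(SiMe3)2 (3.3 equiv), THF, −78 → −10 °C; BzCl (1.05 equiv), −78 °C → rt; then AcOH, H2SO4 (cat.), 100 °C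
Reagents that add atoms: none
Why: The lithium dianion of the hydroxy ketone is C-benzoylated at the methyl group (one-pot variant of the Baker–Venkataraman diketone synthesis), and acid-catalysed cyclodehydration of the only ortho hydroxyl onto the benzoyl carbonyl closes ring C with the methyl group unambiguously at C6.

Step 4
Reactants: 7 5,7-dimethoxy-6-methylflavone
Product: 8 5,7-dihydroxy-6-methylflavone
Conditions: BBr3 (5 equiv), CH2Cl2, −78 °C → rt; MeOH, then H2O
Reagents that add atoms: none
Why: BBr3 cleaves both aryl methyl ethers (Lewis acid ether cleavage) without opening the pyranone, and the two hydroxyls set free differ sharply in acidity, which the next step uses to tell O7 from O5.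

Step 5
Reactants: 8 5,7-dihydroxy-6-methylflavone
Product: 10 7-(benzyloxy)-5-methoxy-6-methylflavone, via 7-O-benzyl ether 9 (not isolated)
Conditions: BnBr (1.05 equiv), K2CO3, acetone/DMF, reflux; then Me2SO4 (3 equiv), K2CO3, reflux
Reagents that add atoms: benzyl bromide, BrCc1ccccc1; dimethyl sulfate, COS(=O)(=O)OC
Why: The C7 hydroxyl is free and acidic while the C5 hydroxyl is hydrogen-bonded to the C4 carbonyl, so one equivalent of benzyl bromide should alkylate O7 only (Williamson ether synthesis), after which excess dimethyl sulfate at reflux etherifies the sluggish O5.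

Step 6
Reactants: 10 7-(benzyloxy)-5-methoxy-6-methylflavone
Product: 11 7-hydroxy-5-methoxy-6-methylflavone
Conditions: H2 (1 atm), Pd/C (10 wt% Pd on carbon), EtOAc/MeOH, rt
Reagents that add atoms: none
Why: Hydrogenolysis of the benzyl ether frees the C7 phenol, the conjugated C2=C3 bond of a flavone being reduced far more slowly at one atmosphere.

Step 7
Reactants: 11 7-hydroxy-5-methoxy-6-methylflavone, 12 isovaleraldehyde
Product: 13 7-hydroxy-5-methoxy-6-methyl-8-[3-methyl-1-(4-methylbenzenesulfonyl)butyl]flavone (racemic)
Conditions: isovaleraldehyde (2 equiv), TolSO2Na (2 equiv), HCO2H/H2O 2:1, 40 °C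
Reagents that add atoms: sodium p-toluenesulfinate, [Na+].Cc1ccc(cc1)S(=O)[O-]
Why: In this acid-promoted three-component sulfonylalkylation (a Mannich/Betti-type ortho-hydroxyalkylation in which sulfinate traps the benzylic cation) C8 is the only unsubstituted carbon of ring A and is activated by the ortho hydroxyl and the para methoxyl, and the racemic centre formed is erased again in step 8.

Step 8
Reactants: 13 7-hydroxy-5-methoxy-6-methyl-8-[3-methyl-1-(4-methylbenzenesulfonyl)butyl]flavone, 14 phloroglucinol
Product: 16 7-hydroxy-5-methoxy-6-methyl-8-[(1R)-3-methyl-1-(2,4,6-trihydroxyphenyl)butyl]flavone, via ortho-quinone methide 15 (not isolated)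
Conditions: quinine-derived squaramide bearing a 3,5-bis(trifluoromethyl)phenyl group (10 mol%), phloroglucinol (3 equiv), sat. aq. NaHCO3, CH2Cl2/MTBE, 0 °C
Reagents that add atoms: none
Why: Bicarbonate releases the ortho-quinone methide by 1,4-elimination of sulfinate, the squaramide N–H bonds hold its C7 carbonyl while the quinuclidine nitrogen holds a phloroglucinol hydroxyl, and the aromatic carbon then adds to one face of the exocyclic alkene (organocatalytic Friedel–Crafts-type conjugate addition to a quinone methide formed in situ), so the methine configuration is set by the catalyst and excess phloroglucinol suppresses double alkylation.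

Step 9
Reactants: 16 7-hydroxy-5-methoxy-6-methyl-8-[(1R)-3-methyl-1-(2,4,6-trihydroxyphenyl)butyl]flavone, 17 iodomethane
Product: 18 8-[(1S)-1-(2-hydroxy-3,3,5,5-tetramethyl-4,6-dioxocyclohex-1-en-1-yl)-3-methylbutyl]-5,7-dimethoxy-6-methylflavone
Conditions: NaOMe (7 equiv), MeI (6 equiv), degassed MeOH, 0 °C → rt; then 1 M HCl
Reagents that add atoms: iodomethane (17), CI
Why: Methoxide turns the trihydroxyphenyl ring into its polyanion, a vinylogous enolate that attacks iodomethane in SN2 fashion at the two ring carbons that carry hydrogen; each is methylated twice because the monomethylated intermediate is reionised at once, so the arene becomes the 4,4,6,6-tetramethyl-1,3,5-trione, which rests as its delocalised enolate until the acidic work-up, while the C7 phenoxide is O-methylated in the same flask. The closest known reaction is the exhaustive C-methylation of acylphloroglucinols with MeI and NaOMe that leads to acetylsyncarpic acid, a dearomative alkylation of a phloroglucinol. No ring is closed and no stereocentre is made: the four bonds of the methine are untouched, so its spatial arrangement is kept, and the descriptor changes from R to S only because the dearomatised ring D now outranks ring A. The step needs C- over O-methylation on the phloroglucinol ring, which the protic solvent and the soft iodide electrophile favour, and no fifth methyl group at the carbon bearing the methine, which the branched benzylic substituent shields on both faces. It also needs the flavone to stay intact, which follows because ring A has no free carbon and its C5 oxygen is already an ether, so it cannot form a phloroglucinol-type dianion, and the pyranone has no enolisable CH2. O-Methylation at C7 in addition closes the retro-Michael path to an ortho-quinone methide and so guards the methine configuration.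

Step 10
Reactants: 18 8-[(1S)-1-(2-hydroxy-3,3,5,5-tetramethyl-4,6-dioxocyclohex-1-en-1-yl)-3-methylbutyl]-5,7-dimethoxy-6-methylflavone
Product: 19 5,7-dihydroxy-8-[(1S)-1-(2-hydroxy-3,3,5,5-tetramethyl-4,6-dioxocyclohex-1-en-1-yl)-3-methylbutyl]-6-methylflavone
Conditions: BBr3 (6 equiv), CH2Cl2, −78 → 0 °C; MeOH, then H2O
Reagents that add atoms: none
Why: BBr3 cleaves the C5 ether (helped by chelation to the C4 carbonyl), the doubly ortho-substituted C7 ether and any ring D methyl enol ether carried over from step 9 (Lewis acid ether cleavage), and it is used here on the flavone because no C2 stereocentre yet exists that ring opening could destroy.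

Step 11
Reactants: 19 5,7-dihydroxy-8-[(1S)-1-(2-hydroxy-3,3,5,5-tetramethyl-4,6-dioxocyclohex-1-en-1-yl)-3-methylbutyl]-6-methylflavone
Product: 20 5,7-bis(methoxymethoxy)-8-{(1S)-1-[2-(methoxymethoxy)-3,3,5,5-tetramethyl-4,6-dioxocyclohex-1-en-1-yl]-3-methylbutyl}-6-methylflavone
Conditions: NaH (4 equiv), MOMCl (4.5 equiv), DMF, 0 °C → rt
Reagents that add atoms: chloromethyl methyl ether, COCCl
Why: Sodium hydride ionises both phenols and the enol fully, which keeps ring D as its enolate and so blocks retro-Michael loss of the triketone, and the hard electrophile alkylates all three oxygens (acetal protection) to one enol ether because the two flanking carbonyls of ring D are equivalent.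

Step 12
Reactants: 20 5,7-bis(methoxymethoxy)-8-{(1S)-1-[2-(methoxymethoxy)-3,3,5,5-tetramethyl-4,6-dioxocyclohex-1-en-1-yl]-3-methylbutyl}-6-methylflavone
Product: 21 (2R,4R)-5,7-bis(methoxymethoxy)-8-{(1S)-1-[2-(methoxymethoxy)-3,3,5,5-tetramethyl-4,6-dioxocyclohex-1-en-1-yl]-3-methylbutyl}-6-methyl-2-phenylchroman-4-ol (2,4-cis)
Conditions: Ru(cod)(2-methylallyl)2 (5 mol%), enantiopure 1,3-bis[1-(naphthalen-1-yl)ethyl]imidazolinium tetrafluoroborate (SINpEt·HBF4, 10 mol%), KOtBu (15 mol%), n-hexane, 70 °C; then 20, toluene/n-hexane, H2 (100 bar), 40 °C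
Reagents that add atoms: none
Why: The ruthenium carbene catalyst hydrogenates the C2=C3 bond of flavones enantioselectively (asymmetric hydrogenation of a chromone) and usually continues to the cis flavan-4-ol, so the 2R configuration should be set by the chiral carbene ligands and not by the remote methine, the acetal-protected ring D cannot chelate the metal, and any flavanone 22 formed alongside is carried into step 13.

Step 13
Reactants: 21 (2R,4R)-5,7-bis(methoxymethoxy)-8-{(1S)-1-[2-(methoxymethoxy)-3,3,5,5-tetramethyl-4,6-dioxocyclohex-1-en-1-yl]-3-methylbutyl}-6-methyl-2-phenylchroman-4-ol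
Product: 22 (2R)-5,7-bis(methoxymethoxy)-8-{(1S)-1-[2-(methoxymethoxy)-3,3,5,5-tetramethyl-4,6-dioxocyclohex-1-en-1-yl]-3-methylbutyl}-6-methylflavanone
Conditions: Dess–Martin periodinane (1.5 equiv), CH2Cl2, 0 °C → rt
Reagents that add atoms: none
Why: Dess–Martin oxidation returns the benzylic secondary alcohol to the ketone under neutral conditions, so C2 is not exposed to base-induced ring opening and the methine is untouched.

Step 14
Reactants: 22 (2R)-5,7-bis(methoxymethoxy)-8-{(1S)-1-[2-(methoxymethoxy)-3,3,5,5-tetramethyl-4,6-dioxocyclohex-1-en-1-yl]-3-methylbutyl}-6-methylflavanone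
Product: 23 (2R)-5,7-dihydroxy-8-[(1S)-1-(2-hydroxy-3,3,5,5-tetramethyl-4,6-dioxocyclohex-1-en-1-yl)-3-methylbutyl]-6-methylflavanone (CNP0249552.1)
Conditions: 3 M aq. HCl, MeOH/THF, rt → 40 °C
Reagents that add atoms: none
Why: Dilute acid hydrolyses the two aryl MOM acetals and the MOM enol ether (acetal cleavage) under conditions too mild for flavanone ring opening, for epimerisation at C2 or for cyclodehydration of the C7 hydroxyl onto ring D.

## Compound list

1 | 2,6-dimethoxytoluene | COc1cccc(OC)c1C | starting material
2 | 2-(3,5-dimethoxy-4-methylphenyl)-4,4,5,5-tetramethyl-1,3,2-dioxaborolane | COc1cc(cc(OC)c1C)B1OC(C)(C)C(C)(C)O1 | intermediate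
3 | 3,5-dimethoxy-4-methylphenol | COc1cc(O)cc(OC)c1C | intermediate
4 | 1-(6-hydroxy-2,4-dimethoxy-3-methylphenyl)ethan-1-one | CC(=O)c1c(O)cc(OC)c(C)c1OC | intermediate
5 | benzoyl chloride | O=C(Cl)c1ccccc1 | starting material
6 | 1-(6-hydroxy-2,4-dimethoxy-3-methylphenyl)-3-phenylpropane-1,3-dione | O=C(CC(=O)c1ccccc1)c1c(O)cc(OC)c(C)c1OC | intermediate
7 | 5,7-dimethoxy-6-methylflavone | COc1cc2oc(-c3ccccc3)cc(=O)c2c(OC)c1C | intermediate
8 | 5,7-dihydroxy-6-methylflavone | Cc1c(O)cc2oc(-c3ccccc3)cc(=O)c2c1O | intermediate
9 | 7-(benzyloxy)-5-hydroxy-6-methylflavone | Cc1c(OCc2ccccc2)cc2oc(-c3ccccc3)cc(=O)c2c1O | intermediate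
10 | 7-(benzyloxy)-5-methoxy-6-methylflavone | COc1c(C)c(OCc2ccccc2)cc2oc(-c3ccccc3)cc(=O)c12 | intermediate
11 | 7-hydroxy-5-methoxy-6-methylflavone | COc1c(C)c(O)cc2oc(-c3ccccc3)cc(=O)c12 | intermediate
12 | isovaleraldehyde (3-methylbutanal) | CC(C)CC=O | starting material
13 | 7-hydroxy-5-methoxy-6-methyl-8-[3-methyl-1-(4-methylbenzenesulfonyl)butyl]flavone, racemic | COc1c(C)c(O)c(C(CC(C)C)S(=O)(=O)c2ccc(C)cc2)c2oc(-c3ccccc3)cc(=O)c12 | intermediate
14 | phloroglucinol (benzene-1,3,5-triol) | Oc1cc(O)cc(O)c1 | starting material
15 | 5-methoxy-6-methyl-8-(3-methylbutylidene)-2-phenyl-8H-chromene-4,7-dione, ortho-quinone methide, drawn as the E isomer (geometry not assigned) | COC1=C(C)C(=O)/C(=C/CC(C)C)C2=C1C(=O)C=C(c1ccccc1)O2 | intermediate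
16 | 7-hydroxy-5-methoxy-6-methyl-8-[(1R)-3-methyl-1-(2,4,6-trihydroxyphenyl)butyl]flavone | COc1c(C)c(O)c([C@H](CC(C)C)c2c(O)cc(O)cc2O)c2oc(-c3ccccc3)cc(=O)c12 | intermediate
17 | iodomethane | CI | starting material
18 | 8-[(1S)-1-(2-hydroxy-3,3,5,5-tetramethyl-4,6-dioxocyclohex-1-en-1-yl)-3-methylbutyl]-5,7-dimethoxy-6-methylflavone | COc1c(C)c(OC)c([C@H](CC(C)C)C2=C(O)C(C)(C)C(=O)C(C)(C)C2=O)c2oc(-c3ccccc3)cc(=O)c12 | intermediate
19 | 5,7-dihydroxy-8-[(1S)-1-(2-hydroxy-3,3,5,5-tetramethyl-4,6-dioxocyclohex-1-en-1-yl)-3-methylbutyl]-6-methylflavone | Oc1c(C)c(O)c([C@H](CC(C)C)C2=C(O)C(C)(C)C(=O)C(C)(C)C2=O)c2oc(-c3ccccc3)cc(=O)c12 | intermediate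
20 | 5,7-bis(methoxymethoxy)-8-{(1S)-1-[2-(methoxymethoxy)-3,3,5,5-tetramethyl-4,6-dioxocyclohex-1-en-1-yl]-3-methylbutyl}-6-methylflavone | COCOc1c(C)c(OCOC)c([C@H](CC(C)C)C2=C(OCOC)C(C)(C)C(=O)C(C)(C)C2=O)c2oc(-c3ccccc3)cc(=O)c12 | intermediate
21 | (2R,4R)-5,7-bis(methoxymethoxy)-8-{(1S)-1-[2-(methoxymethoxy)-3,3,5,5-tetramethyl-4,6-dioxocyclohex-1-en-1-yl]-3-methylbutyl}-6-methyl-2-phenylchroman-4-ol | Cc1c(OCOC)c2c(c([C@H](CC(C)C)C3=C(OCOC)C(C)(C)C(=O)C(C)(C)C3=O)c1OCOC)O[C@@H](c1ccccc1)C[C@H]2O | intermediate
22 | (2R)-5,7-bis(methoxymethoxy)-8-{(1S)-1-[2-(methoxymethoxy)-3,3,5,5-tetramethyl-4,6-dioxocyclohex-1-en-1-yl]-3-methylbutyl}-6-methylflavanone | Cc1c(OCOC)c2c(c([C@H](CC(C)C)C3=C(OCOC)C(C)(C)C(=O)C(C)(C)C3=O)c1OCOC)O[C@@H](c1ccccc1)CC2=O | intermediate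
23 | (2R)-5,7-dihydroxy-8-[(1S)-1-(2-hydroxy-3,3,5,5-tetramethyl-4,6-dioxocyclohex-1-en-1-yl)-3-methylbutyl]-6-methylflavanone (CNP0249552.1) | Cc1c(O)c2c(c([C@H](CC(C)C)C3=C(O)C(C)(C)C(=O)C(C)(C)C3=O)c1O)O[C@@H](c1ccccc1)CC2=O | target

## Summary

Total step count: 14. Longest linear sequence: 14 steps (1 → 23); compounds 5, 12, 14 and 17 are bought.

Steps most likely to fail:

1. Step 9 (key step). What may go wrong: loss of site control during the methylation (O-methylation of phloroglucinol oxygens before the ring is dearomatised, or a fifth C-methylation at the carbon bearing the methine), and base-induced retro-Michael fragmentation through an ortho-quinone methide before O7 is capped, which would scramble the methine. Fallback, setting out from 13 and returning at 19: the tetramethylation is moved to its best-documented substrate. 2,4,6-Trihydroxyacetophenone is treated with iodomethane 17 and NaOMe in MeOH to give acetylsyncarpic acid F1, which is deacetylated in hot aqueous HCl (retro-Claisen) to syncarpic acid F2. F2 then replaces phloroglucinol in the squaramide-catalysed addition to quinone methide 15 released from 13 (aq. NaHCO3, CH2Cl2, 0 °C), which should give ring D adduct F3, a 7-hydroxy-5-methoxyflavone that already carries the complete ring D. BBr3 in CH2Cl2 cleaves the single C5 methyl ether of F3 and delivers 19.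

2. Step 8. What may go wrong: erosion of enantiofacial control by uncatalysed addition of phloroglucinolate at the aqueous interface, tautomerisation of the alkyl-substituted quinone methide to a styrene, or double alkylation of phloroglucinol. Fallback, setting out from 11 and returning at 16: the quinone methide is generated under acidic, homogeneous conditions from a benzylic alcohol. Duff formylation of 11 (hexamethylenetetramine, CF3CO2H, 90 °C) gives 8-formylflavone F4. Excess i-BuMgBr/CeCl3 in THF at −78 °C (the phenoxide forms first and shields the chromone) adds to the aldehyde and gives racemic benzylic alcohol F5. A chiral BINOL-derived phosphoric acid (TRIP, 10 mol%, toluene, molecular sieves) then dehydrates F5 to 15 and directs the attack of phloroglucinol 14 within a hydrogen-bonded ion pair, with no phenoxide present, to give 16.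

3. Step 12. What may go wrong: inhibition of the catalyst by the crowded, polyoxygenated substrate, insufficient catalyst control of the C2 face against the bias of the neighbouring C8 substituent, or over-reduction of a ring D ketone. Fallback, setting out from 20 and returning at 22: the chromone is reduced without a chiral catalyst by 1,4-hydride addition (LiBH(s-Bu)3, THF, −78 °C, then NH4Cl), which should give 22 together with its C2 epimer F6. Because the methine is already fixed, these are diastereomers and are separated by chromatography, and F6 can be recycled by base-induced epimerisation at C2 and renewed separation.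

Further compounds
F1 | step 9 | 2-acetyl-3-hydroxy-4,4,6,6-tetramethylcyclohex-2-ene-1,5-dione (acetylsyncarpic acid) | CC(=O)C1=C(O)C(C)(C)C(=O)C(C)(C)C1=O
F2 | step 9 | 5-hydroxy-2,2,6,6-tetramethylcyclohex-4-ene-1,3-dione (syncarpic acid) | CC1(C)C(=O)C=C(O)C(C)(C)C1=O
F3 | step 9 | 7-hydroxy-8-[(1S)-1-(2-hydroxy-3,3,5,5-tetramethyl-4,6-dioxocyclohex-1-en-1-yl)-3-methylbutyl]-5-methoxy-6-methylflavone | COc1c(C)c(O)c([C@H](CC(C)C)C2=C(O)C(C)(C)C(=O)C(C)(C)C2=O)c2oc(-c3ccccc3)cc(=O)c12
F4 | step 8 | 7-hydroxy-5-methoxy-6-methyl-4-oxo-2-phenyl-4H-chromene-8-carbaldehyde | COc1c(C)c(O)c(C=O)c2oc(-c3ccccc3)cc(=O)c12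
F5 | step 8 | 7-hydroxy-8-(1-hydroxy-3-methylbutyl)-5-methoxy-6-methylflavone, racemic | COc1c(C)c(O)c(C(O)CC(C)C)c2oc(-c3ccccc3)cc(=O)c12
F6 | step 12 | (2S)-5,7-bis(methoxymethoxy)-8-{(1S)-1-[2-(methoxymethoxy)-3,3,5,5-tetramethyl-4,6-dioxocyclohex-1-en-1-yl]-3-methylbutyl}-6-methylflavanone | Cc1c(OCOC)c2c(c([C@H](CC(C)C)C3=C(OCOC)C(C)(C)C(=O)C(C)(C)C3=O)c1OCOC)O[C@H](c1ccccc1)CC2=O
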